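## The problem

Daucane numbering is used: C1 is the methyl-bearing fusion carbon, C2 and C3 are the methylenes of ring A, C4 is the isopropyl carbinol, C5 is the fusion CH, C6 to C10 run round ring B with the second methyl on C8, β is the face of the C1 methyl and α the opposite face. The target **29** is a trans-fused hydroazulene (ring A five-membered, ring B seven-membered) with five stereocentres: quaternary C1 (S), the tertiary carbinol C4 (R), C5 (S), and the esterified carbinols C6 (S) and C10 (R). Only C1 has to be set absolutely, because it can steer the rest: C5 by equilibration to the trans fusion, C4 by sending the isopropyl nucleophile to the α face, C6 through the C4 hydroxyl, and C10 by shielding the β face of ring B. The hidden difficulty is that both ring-B oxygens are α, the face from which external reagents reach C6 and C10, so hydride reduction of a C6 or C10 ketone would put hydrogen, not oxygen, on that face. The fragile parts are the angelate (a (Z)-enoate that isomerises to the tiglate), the allylic C10 ester, the tertiary C4 alcohol β to C6, and two different esters on similar secondary carbinols. The enabling feature is that C6 and C10 are bonded to the two fusion carbons C5 and C1. O–C6–C5–C1–C10–O is thus what remains of a cyclobutane-1,2-diol on C1, C5, C6 and C10 after its C6–C10 bond is cleaved, and ring A with oxygen at C4 is a cyclopentenone.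

## Retrosynthesis

**C10 ester.** The acyl–oxygen bond of the angelate is cut last, **29** ⇒ **27** + **28**. The (Z)-enoate is the least robust group, and in **27** the only other hydroxyl is tertiary. The forward step needs an acylation that does not isomerise the double bond.

**C10 oxygen and the C8=C9 alkene.** Reducing a C8=C9–C10 enone would be the short way, but hydride would enter anti to the C1 methyl and give the 10β-alcohol. The C10–O bond is therefore cut as an oxygen delivered to an alkene: **27** ⇒ epoxide **24** ⇒ C9=C10 alkene **23**. The peracid uses the same α-face preference that defeats the reduction. The forward steps need opening at C9 and an elimination toward C8, which requires the C8 hydrogen to be β.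

**C6 ester and C6 carbinol.** The anisoate is cut (**23** ⇒ **21** + **22**) and the C6 carbinol is traced to ketone **20**. External hydride would again attack from α, so the reduction must be delivered from the β-oriented C4 hydroxyl. This is why the C4 carbinol has to exist before C6 is reduced.

**C4–isopropyl bond.** **20** ⇒ ketal **19** ⇒ ketone **17** + **18**. On ring A the β face of C4 carries the vicinal C5–C6 bond and the C1 methyl, so addition from α gives the required 4β-hydroxyl. C6 must be masked, because a free C4/C6 diketone would be an enolised 1,3-dione.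

**Alkene position and C8.** The C9=C10 alkene with 8β-H is traced to the C10 ketone: **17** ⇒ **16** ⇒ tosylhydrazone **14** ⇒ enone **13** ⇒ ketone **10**. Going through the enone removes the C8 stereocentre that the photocycloaddition cannot control reliably. The reductive transposition then sets it again from C10.

**Ring fusion and ketone differentiation.** **10** ⇒ **9** ⇒ **8**. The C10 ketone sits next to quaternary C1, so C6 alone is ketalised. The trans fusion comes from equilibration through the C6 enol.

**Ring B.** Reconnecting C6–C10 turns diketone **8** into cyclobutanediol **7**, i.e. alcohol **6** and ketone **5**. The cut removes the seven-membered ring altogether. The C4 carbonyl has to be reduced before the diol is freed, otherwise a retro-aldol opens C5–C6.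

**Key disconnection.** Cutting C1–C10 and C5–C6 of **5** gives enone **4** and the symmetric enediol ether **3**. The alkene is symmetric, so no regiochemistry arises, and C1 is formed as an all-carbon quaternary centre together with ring A.

**Alkene partner.** **3** ⇒ **1** + **2** by an acyloin condensation with silyl trapping; each molecule of **3** carries two silyl groups from **2**.

## Roads not taken

**Alternative 1:** The cut is C1–C5 and C7–C8 of ring B. In the forward sense the oxyallyl cation made by Zn–Cu reduction of 1,1,3,3-tetrabromopropan-2-one A2 adds across the 2 and 5 positions of 2,5-dimethylfuran A1. Debromination gives the meso oxabicycle 1,5-dimethyl-8-oxabicyclo[3.2.1]oct-6-en-3-one A3.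
- Merits: two operations from bulk chemicals, no photochemistry, and ring B arrives with both methyl carbons, the C6 carbonyl and a C9=C10 alkene. A meso compound invites catalytic desymmetrisation.
- Weak points: C1 is an oxygen-bearing bridgehead and must become an all-carbon quaternary centre. The bridge oxygen sits on C1 and C8 but is needed on C10, which demands C1–O ionisation with C–C bond formation and a 1,3-allylic shift of oxygen. Ring A still has to be annulated with two more C–C bonds.
- Comparison: up to ring B this road is shorter and more scalable than the chosen one. The chosen plan sets against it that C1 is made directly as a C–C quaternary centre, with ring A and the C4 oxygen delivered in the same step.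

**Alternative 2:** The cut is C3–C4. Forward, SmI2 reduces the primary iodide of the iodo ketone A4 and the organosamarium adds to the isopropyl ketone, giving the bis-silyl ether A5 of the triol core.
- Merits: ring A and the tertiary carbinol form together in one mild, chemoselective late step. Only desilylation and two acylations remain.
- Weak points: A4 already holds C1, C5, C6, C10 and the trisubstituted alkene, so the whole stereochemical burden of ring B moves into an unsolved synthesis of a heavily substituted cycloheptene. Chelation control of C4 through a bulky silyl ether is not assured.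
- Comparison: as an end game it is gentler than the organocerium addition of step 11 and avoids the C4 redox detour of steps 3 and 10. The chosen plan sets against it that its key step actually builds ring B and C1.

**Alternative 3:** The cut is C1–C5 and C1–C10. Forward, a chiral carbenoid (for example from Rh2(S-PTTL)4, or Cu(MeCN)4PF6 with a bis(oxazoline)) generated from the diazoketone A6 cyclopropanates the ipso–ortho bond. The norcaradiene opens to the dihydroazulenone A7.
- Merits: one catalytic step turns a flat arene into the full bicyclic skeleton with quaternary C1, both methyls and oxygen on C6 and C10. The precedent for catalytic control of C1 is better than for the photocycloaddition chosen here.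
- Weak points: the carbonyl of A7 is at C2, whereas the target needs oxygen at C4 and none at C2. α-Methyl diazoketones tend to undergo 1,2-hydride shift. C5, C6 and C10 must all be created from a planar triene with only C1 as guide, and the same anti-to-methyl bias would again put hydrogen on the α face at C10.
- Comparison: this road is shorter to the skeleton and stronger on enantiocontrol. The chosen plan sets against it oxygen at C4 from the outset, an sp3 C5 that equilibration corrects, and C6/C10 ketones that sterics tell apart.

Key step: step 2

Assumption: the (S)-prolinol-derived catalyst is taken to expose the enone face that gives the (1S) adduct; if induction on a cyclopentenone runs the other way, the (R)-catalyst is used and nothing else changes.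

Remark: compounds 5 to 11 are drawn as the C8 epimer expected from addition anti to the ring methyl of 3; the other epimer follows the same steps and merges at 12.

Step 1
Reactants: 1 dimethyl 3-methylpentanedioate; 2 chlorotrimethylsilane
Product: 3 4-methyl-1,2-bis(trimethylsilyloxy)cyclopent-1-ene
Conditions: Na (4.2 equiv), Me3SiCl (4.5 equiv), toluene, reflux
Reagents that add atoms: chlorotrimethylsilane, C[Si](C)(C)Cl
Why: Rühlmann variant of the acyloin condensation; sodium reduces both esters and the chlorosilane traps the five-membered enediolate and the methoxide as they form, which suppresses Dieckmann condensation. Each enediolate oxygen takes one silyl group, so two molecules of 2 end up in 3 and two more are consumed by the methoxide; the product is achiral.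

Step 2
Reactants: 3 4-methyl-1,2-bis(trimethylsilyloxy)cyclopent-1-ene; 4 3-methylcyclopent-2-en-1-one
Product: 5 cis-anti-cis photoadduct (tricyclic C4 ketone with the C1–C10/C5–C6 cyclobutane; 1β-methyl; 5β-H; 6α,10α-bis(trimethylsilyloxy))
Conditions: hν (λ = 366 nm), oxazaborolidine·AlBr3 (50 mol %; from (S)-α,α-bis(3,5-dimethylphenyl)prolinol and 2,4,6-trifluorophenylboronic acid), 3 (5 equiv), CH2Cl2, −75 °C
Reagents that add atoms: none
Why: Proposed new method: the Lewis-acid-bound enone absorbs at longer wavelength than the free enone, is excited selectively and crosses to the triplet, which bonds through one olefinic carbon to the electron-rich alkene and gives a 1,4-biradical that closes the four-membered ring by radical recombination after spin inversion, so C1–C10 and C5–C6 form stepwise. The closest known reactions are the uncatalysed [2+2] photocycloaddition of cyclopent-2-enones to 1,2-bis(trimethylsilyloxy)cycloalkenes and the oxazaborolidine–AlBr3-catalysed enantioselective intermolecular [2+2] photocycloaddition of cyclohex-2-enones to alkenes; joining the two on a cyclopentenone and an enediol disilyl ether is the untested element. C1 is controlled by the catalyst, which shields one enone face. C5 must be cis to C1 because a trans-fused bicyclo[3.2.0]heptanone is too strained. C6 and C10 are cis by the geometry of the cyclopentene and lie anti to ring A so that the two five-membered rings stay apart. C8 should form mainly anti to the incoming enone but does not matter, since it is erased in step 7. The alkene is symmetric, so there is no regiochemical question. A thermal Mukaiyama–Michael reaction should be slow at −75 °C because both reacting carbons are fully substituted.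

Step 3
Reactants: 5 cis-anti-cis photoadduct
Product: 6 4α-alcohol of 5 (hydroxyl on the concave face of ring A, cis to C6 and C10)
Conditions: iBu2AlH, CH2Cl2, −78 °C; aqueous KNaC4H4O6
Reagents that add atoms: none
Why: Hydride reduction from the convex face of the bicyclo[3.2.0]heptanone. The C4 carbonyl must go before the C6 oxygen is freed, or a retro-aldol would open C5–C6; the C4 configuration is immaterial because it is re-oxidised in step 10.

Step 4
Reactants: 6 4α-alcohol of 5
Product: 8 cis-fused (5β-H) 4α-hydroxy-1β,8α-dimethylbicyclo[5.3.0]decane-6,10-dione, via tricyclic triol 7 (not isolated)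
Conditions: K2CO3 (cat.), MeOH, rt; then Pb(OAc)4, CH2Cl2, 0 °C
Reagents that add atoms: none
Why: Methanolysis frees the cis-cyclobutane-1,2-diol and Pb(OAc)4 cleaves it through the cyclic lead diester (Criegee glycol cleavage), helped by release of ring strain; this breaks C6–C10 and opens ring B as a 1,4-diketone. The C4 hydroxyl has no vicinal partner and survives; C5 keeps the cis configuration of the photoadduct.

Step 5
Reactants: 8 cis-fused hydroxy dione
Product: 9 trans-fused (5α-H) 4α-hydroxy-1β,8α-dimethylbicyclo[5.3.0]decane-6,10-dione
Conditions: K2CO3, MeOH, 0 °C → rt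
Reagents that add atoms: none
Why: Base-mediated epimerisation through the C6 enolate; the trans-fused hydroazulenone with the carbonyl in the seven-membered ring should be the more stable isomer, and the C4 oxygen and C6 then stand trans on ring A. A free β-hydroxyl is a poor leaving group, so E1cB loss of the C4 oxygen should be slow.

Step 6
Reactants: 9 trans-fused hydroxy dione
Product: 10 6,6-ethylenedioxy-4α-hydroxy-1β,8α-dimethyl-trans-bicyclo[5.3.0]decan-10-one
Conditions: HOCH2CH2OH (1.5 equiv), PPTS (cat.), benzene, reflux (Dean–Stark)
Reagents that add atoms: ethylene glycol, OCCO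
Why: Acid-catalysed acetalisation is sterically selective: the C10 carbonyl is flanked by quaternary C1 and should react much more slowly than C6. The mask is needed because C4 later becomes a ketone.

Step 7
Reactants: 10 C6 ketal
Product: 13 6,6-ethylenedioxy-4α-hydroxy-1β,8-dimethyl-trans-bicyclo[5.3.0]dec-8-en-10-one, via bis-silyl enol ether 11 (not isolated), via silyl ether enone 12 (not isolated)
Conditions: LiN(iPr)2 (2.3 equiv), Me3SiCl, THF, −78 °C; Pd(OAc)2 (1.1 equiv), MeCN, rt; K2CO3, MeOH, 0 °C
Reagents that add atoms: none
Why: Saegusa–Ito oxidation: the C10 ketone can enolise only toward C9, and the silyl enol ether is dehydrogenated through a palladium enolate and β-hydride elimination of the C8 hydrogen. This erases the uncontrolled C8 centre; the hydroxyl is silylated in passing and freed again by methanolysis.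

Step 8
Reactants: 13 enone
Product: 14 (E)-tosylhydrazone of 13
Conditions: TsNHNH2, PPTS (cat.), THF, 4 Å molecular sieves, 50 °C
Reagents that add atoms: 4-methylbenzenesulfonohydrazide, Cc1ccc(cc1)S(=O)(=O)NN
Why: Condensation of the conjugated ketone with tosylhydrazide; the sulfonamide nitrogen should settle anti to quaternary C1. The β-methyl on the enone disfavours conjugate addition.

Step 9
Reactants: 14 (E)-tosylhydrazone
Product: 16 6,6-ethylenedioxy-1β,8α-dimethyl-trans-bicyclo[5.3.0]dec-9-en-4α-ol (8β-H), via allylic diazene 15 (not isolated)
Conditions: catecholborane (3 equiv), CHCl3, 0 °C; then NaOAc·3H2O, 60 °C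
Reagents that add atoms: none
Why: Alkene-transposing variant of the Wolff–Kishner reduction: hydride adds to C=N from the α face, anti to the axial C1 methyl, and loss of sulfinate gives the 10β-diazene. The diazene hands its hydrogen to C8 across the same β face in a retro-ene step with loss of N2, which sets 8β-H and moves the alkene to C9=C10.

Step 10
Reactants: 16 alkenol
Product: 17 6,6-ethylenedioxy-1β,8α-dimethyl-trans-bicyclo[5.3.0]dec-9-en-4-one
Conditions: Dess–Martin periodinane, pyridine, CH2Cl2, 0 °C → rt
Reagents that add atoms: none
Why: Dess–Martin oxidation of the secondary alcohol under buffered, non-enolising conditions, so that C5, now α to a cyclopentanone, keeps the trans configuration.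

Step 11
Reactants: 17 ketone; 18 isopropylmagnesium chloride
Product: 19 6,6-ethylenedioxy-8βH-dauc-9-en-4β-ol (4α-isopropyl)
Conditions: CeCl3, THF, −78 °C
Reagents that add atoms: none
Why: Organocerium addition, chosen for its low basicity (no enolisation, no C5 epimerisation). The reagent attacks the α face because the vicinal C5–C6 bond and the C1 methyl both lie on the β face of ring A, giving 4β-OH and 4α-isopropyl.

Step 12
Reactants: 19 ketal
Product: 20 4β-hydroxy-8βH-dauc-9-en-6-one
Conditions: PPTS (cat.), acetone/H2O (10:1), rt → 40 °C
Reagents that add atoms: water, O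
Why: Mild acid-catalysed hydrolysis of the dioxolane; the conditions are kept gentle because the product is a tertiary aldol that could dehydrate.

Step 13
Reactants: 20 β-hydroxy ketone
Product: 21 8βH-dauc-9-ene-4β,6α-diol
Conditions: Me4NBH(OAc)3, MeCN/AcOH (1:1), −20 °C
Reagents that add atoms: none
Why: Evans–Saksena hydroxyl-directed reduction: the C4 hydroxyl exchanges onto boron and hydride is delivered through a six-membered transition state to the β face of C6, giving the 6α-alcohol. The reagent is too weak to reduce a ketone it cannot reach in this way, so the undirected α attack is suppressed.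

Step 14
Reactants: 21 diol; 22 4-methoxybenzoyl chloride
Product: 23 4β-hydroxy-8βH-dauc-9-en-6α-yl 4-methoxybenzoate
Conditions: DMAP (cat.), pyridine, CH2Cl2, 0 °C → rt
Reagents that add atoms: none
Why: DMAP-catalysed acylation; only the secondary C6 hydroxyl reacts, the tertiary C4 hydroxyl being too hindered.

Step 15
Reactants: 23 alkene
Product: 24 9α,10α-epoxy-4β-hydroxy-8βH-daucan-6α-yl 4-methoxybenzoate
Conditions: mCPBA, CH2Cl2, 0 °C
Reagents that add atoms: 3-chloroperoxybenzoic acid, OOC(=O)c1cccc(Cl)c1
Why: Prilezhaev epoxidation; the peracid should approach C9=C10 from the α face because the β face is covered by the angular, necessarily pseudoaxial methyl on the adjacent quaternary C1, whereas the 8α-methyl can turn pseudoequatorial. This puts oxygen on C10 in the α configuration that ketone reduction cannot give.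

Step 16
Reactants: 24 epoxide
Product: 27 4β,10α-dihydroxydauc-8-en-6α-yl 4-methoxybenzoate, via hydroxy selenide 25 (not isolated), via selenoxide 26 (not isolated)
Conditions: PhSeSePh, NaBH4, EtOH, 60 °C; then THF, 30% H2O2, 0 °C → rt
Reagents that add atoms: none
Why: Phenylselenolate opens the epoxide at C9 with inversion (C10 is neopentyl), and oxidation gives the selenoxide, which undergoes syn-elimination. Selenoxides eliminate away from a β-hydroxyl, and the 8β-hydrogen set in step 9 is syn to the 9β-selenium, so the alkene returns to C8=C9 and the 10α-hydroxyl stays.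

Step 17
Reactants: 27 allylic alcohol; 28 angelic acid
Product: 29 (1S,4R,5S,6S,10R)-10α-angeloyloxy-4β-hydroxydauc-8-en-6α-yl 4-methoxybenzoate
Conditions: 2,4,6-trichlorobenzoyl chloride, Et3N, toluene, rt; then 27, 80 °C
Reagents that add atoms: none
Why: Yamaguchi-type mixed-anhydride esterification run without DMAP, the additive that isomerises angelates to tiglates. The secondary allylic hydroxyl reacts and the tertiary one does not; the (Z)-ester goes on last.

## Compound list

1 | dimethyl 3-methylpentanedioate | COC(=O)CC(C)CC(=O)OC | starting material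
2 | chlorotrimethylsilane | C[Si](C)(C)Cl | starting material
3 | 4-methyl-1,2-bis(trimethylsilyloxy)cyclopent-1-ene | CC1CC(O[Si](C)(C)C)=C(O[Si](C)(C)C)C1 | intermediate
4 | 3-methylcyclopent-2-en-1-one | CC1=CC(=O)CC1 | starting material
5 | cis-anti-cis photoadduct: tricyclic C4 ketone, C1–C10/C5–C6 cyclobutane, 1β-methyl, 5β-H, 6α,10α-bis(trimethylsilyloxy), 8-methyl on the side of the outer ring that carries the silyloxy groups | C[C@]12CCC(=O)[C@H]1[C@]1(O[Si](C)(C)C)C[C@@H](C)C[C@]21O[Si](C)(C)C | intermediate
6 | 4α-alcohol of 5 | C[C@]12CC[C@@H](O)[C@H]1[C@]1(O[Si](C)(C)C)C[C@@H](C)C[C@]21O[Si](C)(C)C | intermediate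
7 | tricyclic 4α,6α,10α-triol | C[C@]12CC[C@@H](O)[C@H]1[C@]1(O)C[C@@H](C)C[C@]21O | intermediate
8 | cis-fused (5β-H) 4α-hydroxy-1β,8α-dimethylbicyclo[5.3.0]decane-6,10-dione | O=C1C[C@H](C)CC(=O)[C@H]2[C@]1(C)CC[C@H]2O | intermediate
9 | trans-fused (5α-H) 4α-hydroxy-1β,8α-dimethylbicyclo[5.3.0]decane-6,10-dione | O=C1C[C@H](C)CC(=O)[C@@H]2[C@]1(C)CC[C@H]2O | intermediate
10 | 6,6-ethylenedioxy-4α-hydroxy-1β,8α-dimethyl-trans-bicyclo[5.3.0]decan-10-one | O=C1C[C@H](C)CC3(OCCO3)[C@@H]2[C@]1(C)CC[C@H]2O | intermediate
11 | 4α,10-bis(trimethylsilyloxy) C9=C10 enol ether of 10 | C[Si](C)(C)OC1=C[C@H](C)CC3(OCCO3)[C@@H]2[C@]1(C)CC[C@H]2O[Si](C)(C)C | intermediate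
12 | 4α-trimethylsilyl ether of enone 13 | O=C1C=C(C)CC3(OCCO3)[C@@H]2[C@]1(C)CC[C@H]2O[Si](C)(C)C | intermediate
13 | 6,6-ethylenedioxy-4α-hydroxy-1β,8-dimethyl-trans-bicyclo[5.3.0]dec-8-en-10-one | O=C1C=C(C)CC3(OCCO3)[C@@H]2[C@]1(C)CC[C@H]2O | intermediate
14 | (E)-tosylhydrazone of 13 | Cc1ccc(cc1)S(=O)(=O)N/N=C1\C=C(C)CC3(OCCO3)[C@@H]2[C@]1(C)CC[C@H]2O | intermediate
15 | 10β-diazenyl C8=C9 alkene (allylic diazene) | N=N[C@H]1C=C(C)CC3(OCCO3)[C@@H]2[C@]1(C)CC[C@H]2O | intermediate
16 | 6,6-ethylenedioxy-1β,8α-dimethyl-trans-bicyclo[5.3.0]dec-9-en-4α-ol (8β-H) | C1=C[C@H](C)CC3(OCCO3)[C@@H]2[C@]1(C)CC[C@H]2O | intermediate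
17 | 6,6-ethylenedioxy-1β,8α-dimethyl-trans-bicyclo[5.3.0]dec-9-en-4-one | C1=C[C@H](C)CC3(OCCO3)[C@@H]2[C@]1(C)CCC2=O | intermediate
18 | isopropylmagnesium chloride | CC(C)[Mg]Cl | starting material
19 | 6,6-ethylenedioxy-8βH-dauc-9-en-4β-ol (4α-isopropyl) | C1=C[C@H](C)CC3(OCCO3)[C@@H]2[C@]1(C)CC[C@@]2(O)C(C)C | intermediate
20 | 4β-hydroxy-8βH-dauc-9-en-6-one | C1=C[C@H](C)CC(=O)[C@@H]2[C@]1(C)CC[C@@]2(O)C(C)C | intermediate
21 | 8βH-dauc-9-ene-4β,6α-diol | C1=C[C@H](C)C[C@H](O)[C@@H]2[C@]1(C)CC[C@@]2(O)C(C)C | intermediate
22 | 4-methoxybenzoyl chloride | COc1ccc(cc1)C(Cl)=O | starting material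
23 | 4β-hydroxy-8βH-dauc-9-en-6α-yl 4-methoxybenzoate | C1=C[C@H](C)C[C@H](OC(=O)c3ccc(OC)cc3)[C@@H]2[C@]1(C)CC[C@@]2(O)C(C)C | intermediate
24 | 9α,10α-epoxy-4β-hydroxy-8βH-daucan-6α-yl 4-methoxybenzoate | O1[C@@H]2[C@H]1[C@H](C)C[C@H](OC(=O)c3ccc(OC)cc3)[C@@H]4[C@]2(C)CC[C@@]4(O)C(C)C | intermediate
25 | 4β,10α-dihydroxy-9β-phenylselanyl-8βH-daucan-6α-yl 4-methoxybenzoate | O[C@@H]1[C@@H]([Se]c3ccccc3)[C@H](C)C[C@H](OC(=O)c4ccc(OC)cc4)[C@@H]2[C@]1(C)CC[C@@]2(O)C(C)C | intermediate
26 | selenoxide of 25 | O[C@@H]1[C@@H]([Se](=O)c3ccccc3)[C@H](C)C[C@H](OC(=O)c4ccc(OC)cc4)[C@@H]2[C@]1(C)CC[C@@]2(O)C(C)C | intermediate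
27 | 4β,10α-dihydroxydauc-8-en-6α-yl 4-methoxybenzoate | O[C@@H]1C=C(C)C[C@H](OC(=O)c2ccc(OC)cc2)[C@@H]2[C@]1(C)CC[C@@]2(O)C(C)C | intermediate
28 | angelic acid, (Z)-2-methylbut-2-enoic acid | C/C=C(/C)C(=O)O | starting material
29 | (1S,4R,5S,6S,10R)-10α-angeloyloxy-4β-hydroxydauc-8-en-6α-yl 4-methoxybenzoate | C/C=C(/C)C(=O)O[C@@H]1C=C(C)C[C@H](OC(=O)c2ccc(OC)cc2)[C@@H]2[C@]1(C)CC[C@@]2(O)C(C)C | target

## Step count and least certain steps

Total: 17 steps. Longest linear sequence: 17 steps, from 1 to 29; compounds 4, 18, 22 and 28 are purchased and enter along the way.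

**(a) The photocycloaddition (step 2, key step, proposed new method).** The most likely failure is poor discrimination of the two enone faces, since this catalyst class has its record on six-membered enones. A racemic background reaction of unbound enone and Lewis-acid-induced loss of silyl groups from 3 would add to it. The fallback uses known chemistry only and sets out from 3 and 4. They are irradiated without Lewis acid (λ ≈ 350 nm, CH2Cl2, −20 °C), which gives 5 together with the mirror-image photoadduct F1. Reduction with iBu2AlH as in step 3 gives 6 with the mirror-image alcohol F2. Acylation of the mixture with (1S)-camphanic chloride (pyridine, DMAP) gives the camphanate of 6 F3 and the diastereomeric camphanate F4, which are separated by chromatography or crystallisation. Methanolysis of F3 (K2CO3, MeOH) removes the acyl group and both silyl groups and gives triol 7, where the route is rejoined before the Pb(OAc)4 cleavage.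

**(b) The reductive alkene transposition (step 9).** Hydride delivery to a hindered, conjugated C=N bond may be slow, or may occur partly from the β face, which would leave the C8 hydrogen α and block the later syn-elimination. The fallback sets out from 10. Condensation with TsNHNH2 gives the saturated tosylhydrazone F5, and a Shapiro reaction (nBuLi, THF/TMEDA, −78 → 0 °C) gives the C10 alkenyllithium F6, which is protonated on work-up to 16. This path inherits C8 from the photocycloaddition instead of creating it, so it suits the case where step 2 proves cleanly anti-selective; it returns at 16.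

**(c) The directed reduction (step 13).** Exchange of the hindered tertiary C4 hydroxyl onto boron may be too slow, so the reduction stalls or loses its direction. The fallback sets out from 20. LiBH(sBu)3 (THF, −78 °C) attacks C6 from the open α side and should give the 6β-alcohol F7. A Mitsunobu reaction of F7 with 4-methoxybenzoic acid (PPh3, DIAD) then inverts C6 and installs the ester in one operation, returning at 23.

**(d) The epoxidation (step 15).** Facial selectivity may be poor, because the 8α-methyl lies on the α face next to C9 and the 4β-hydroxyl could guide the peracid to the β face by hydrogen bonding. The fallback sets out from 23 and suits the case where electrophiles prefer the β face. NBS in aqueous DME should then form the β-bromonium ion, which water opens from the α side at C9 (C10 is neopentyl) to give the 10β-bromo-9α-hydroxy compound F8. Ag2O (acetone, rt) closes the 9α-oxygen onto C10 with inversion and gives the α-epoxide 24, where the route is rejoined. The oxygen is thus delivered as a nucleophile anti to the electrophile and no longer on the face the electrophile chooses.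

**(e) Epoxide opening and selenoxide elimination (step 16).** The selenolate must enter at C9 syn to the C1 methyl in a 1,3-relationship, so opening may be slow enough for ester cleavage to compete, and part of the selenoxide may eliminate toward C10. The fallback sets out from 23. Dihydroxylation (OsO4 cat., NMO) from the α face gives the 9α,10α-diol F9. The less hindered C9 hydroxyl is mesylated (MsCl, Et3N, −20 °C) to the 9-mesylate F10, and DBU brings about anti-elimination, the 8β-hydrogen being antiperiplanar to the 9α leaving group. This returns at 27.

**(f) The angeloylation (step 17).** Acylation of the hindered pseudoaxial C10 hydroxyl may be slow, and forcing it invites Z-to-E isomerisation. The fallback sets out from 27. Esterification with 2-[bis(2,2,2-trifluoroethoxy)phosphoryl]propanoic acid (N,N′-dicyclohexylcarbodiimide, DMAP) gives the phosphonopropanoate F11. A Still–Gennari olefination with acetaldehyde (KN(SiMe3)2, 18-crown-6, THF, −78 °C) then builds the (Z)-2-methylbut-2-enoate on the molecule and returns at 29.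

## Further compounds

F1 | step 2 | enantiomer of 5 | C[C@@]12CCC(=O)[C@@H]1[C@@]1(O[Si](C)(C)C)C[C@H](C)C[C@@]21O[Si](C)(C)C
F2 | step 2 | enantiomer of 6 | C[C@@]12CC[C@H](O)[C@@H]1[C@@]1(O[Si](C)(C)C)C[C@H](C)C[C@@]21O[Si](C)(C)C
F3 | step 2 | (1S)-camphanate of 6 | C[C@]12CC[C@@H](OC(=O)[C@@]34CC[C@@](C)(C(=O)O3)C4(C)C)[C@H]1[C@]1(O[Si](C)(C)C)C[C@@H](C)C[C@]21O[Si](C)(C)C
F4 | step 2 | (1S)-camphanate of the enantiomer of 6 | C[C@@]12CC[C@H](OC(=O)[C@@]34CC[C@@](C)(C(=O)O3)C4(C)C)[C@@H]1[C@@]1(O[Si](C)(C)C)C[C@H](C)C[C@@]21O[Si](C)(C)C
F5 | step 9 | (E)-tosylhydrazone of 10 | Cc1ccc(cc1)S(=O)(=O)N/N=C1\C[C@H](C)CC3(OCCO3)[C@@H]2[C@]1(C)CC[C@H]2O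
F6 | step 9 | C10 alkenyllithium (lithium alkoxide) from F5 | [Li]C1=C[C@H](C)CC3(OCCO3)[C@@H]2[C@]1(C)CC[C@H]2O[Li]
F7 | step 13 | 8βH-dauc-9-ene-4β,6β-diol | C1=C[C@H](C)C[C@@H](O)[C@@H]2[C@]1(C)CC[C@@]2(O)C(C)C
F8 | step 15 | 10β-bromo-4β,9α-dihydroxy-8βH-daucan-6α-yl 4-methoxybenzoate | Br[C@H]1[C@H](O)[C@H](C)C[C@H](OC(=O)c3ccc(OC)cc3)[C@@H]2[C@]1(C)CC[C@@]2(O)C(C)C
F9 | step 16 | 4β,9α,10α-trihydroxy-8βH-daucan-6α-yl 4-methoxybenzoate | O[C@@H]1[C@H](O)[C@H](C)C[C@H](OC(=O)c3ccc(OC)cc3)[C@@H]2[C@]1(C)CC[C@@]2(O)C(C)C
F10 | step 16 | 9α-methanesulfonate of F9 | O[C@@H]1[C@H](OS(C)(=O)=O)[C@H](C)C[C@H](OC(=O)c3ccc(OC)cc3)[C@@H]2[C@]1(C)CC[C@@]2(O)C(C)C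
F11 | step 17 | 10α-{2-[bis(2,2,2-trifluoroethoxy)phosphoryl]propanoyloxy}-4β-hydroxydauc-8-en-6α-yl 4-methoxybenzoate | CC(C(=O)O[C@@H]1C=C(C)C[C@H](OC(=O)c2ccc(OC)cc2)[C@@H]2[C@]1(C)CC[C@@]2(O)C(C)C)P(=O)(OCC(F)(F)F)OCC(F)(F)F
A1 | alternative 1 | 2,5-dimethylfuran | Cc1ccc(C)o1
A2 | alternative 1 | 1,1,3,3-tetrabromopropan-2-one | BrC(Br)C(=O)C(Br)Br
A3 | alternative 1 | 1,5-dimethyl-8-oxabicyclo[3.2.1]oct-6-en-3-one (meso) | C[C@@]12C=C[C@@](C)(O1)CC(=O)C2
A4 | alternative 2 | iodo ketone: cycloheptene with 2-iodoethyl and methyl on C1, 2-methylpropanoyl on C5, 6α-tert-butyldimethylsilyloxy and 10α-triethylsilyloxy | CC[Si](CC)(CC)O[C@@H]1C=C(C)C[C@H](O[Si](C)(C)C(C)(C)C)[C@@H](C(=O)C(C)C)[C@]1(C)CCI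
A5 | alternative 2 | 6α-tert-butyldimethylsilyloxy-10α-triethylsilyloxydauc-8-en-4β-ol | CC[Si](CC)(CC)O[C@@H]1C=C(C)C[C@H](O[Si](C)(C)C(C)(C)C)[C@@H]2[C@]1(C)CC[C@@]2(O)C(C)C
A6 | alternative 3 | 2-diazo-5-(2,6-dimethoxy-4-methylphenyl)pentan-3-one | CC(=[N+]=[N-])C(=O)CCc1c(OC)cc(C)cc1OC
A7 | alternative 3 | 4,8-dimethoxy-6,8a-dimethyl-3,8a-dihydroazulen-1(2H)-one | COC1=CC(C)=CC(OC)=C2CCC(=O)[C@]12C
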